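The leftover is the place to start: at the last reading of the spring run, 5.9 min, a share of 50.4 % of the starting material charged is not standing as target, while the summer run, with more catalyst, keeps 41.2 % out of target at the same time. Target in straight proportion to catalyst cannot hold on the share itself, since the spring share scaled to the autumn catalyst comes to 124 %, more than the whole charge. It nearly holds on another quantity: the spring run at its last reading stands at 1.23 mM⁻¹ in the odds per catalyst, the target share over the share not in target, divided by the catalyst charge. The summer run stands at 1.19 mM⁻¹, slightly lower.

| flask | starting material | reagent | catalyst | time |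
|---|---|---|---|---|
| spring | 80.0 mM | 88.0 mM | 0.800 mM |  |
| dawn | 40.0 mM | 48.0 mM | 0.800 mM |  |
| summer | 80.0 mM | 88.0 mM | 1.20 mM |  |
| autumn | 80.0 mM | 88.0 mM | 2.00 mM | 5.9 min |

| run | time / min | [target] / mM |
|---|---|---|
| spring run | 0.98 | 19.95 |
| spring run | 2.0 | 30.06 |
| spring run | 3.0 | 34.94 |
| spring run | 3.9 | 37.28 |
| spring run | 4.9 | 38.92 |
| spring run | 5.9 | 39.70 |
| dawn run | 0.98 | 8.64 |
| dawn run | 2.0 | 14.07 |
| dawn run | 3.0 | 17.53 |
| dawn run | 3.9 | 18.92 |
| dawn run | 4.9 | 20.56 |
| dawn run | 5.9 | 21.04 |
| summer run | 0.98 | 27.04 |
| summer run | 2.0 | 38.71 |
| summer run | 3.0 | 43.07 |
| summer run | 3.9 | 45.49 |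
| summer run | 4.9 | 46.21 |
| summer run | 5.9 | 47.03 |

(readings scatter by 0.2 mM)

1. reaction order in [catalyst] at the outset, round the charge of the spring run, defined at two percent of the starting material turned into target
2. target in the autumn run at 5.9 min, as a share of the starting material charged

- Overall: starting material + reagent -> target, with catalyst as catalyst.
- Constant volume, constant temperature.
- Readings of a species count what is bound in complexes too.
- "The second partner" is reagent.
- An order is taken over about fifteen percent of the charge, up and down.

A first round takes the spring value unchanged to the autumn catalyst and gives odds of 2.46, a share of 71.1 %. A second round puts that answer back with the observed drift, drawn as a straight line in catalyst through the spring and summer values, so the autumn run gets 1.10 mM⁻¹ and, at the same clock time, a share of 68.8 %. The odds at the first readings of the summer and spring runs, set against their catalyst ratio, give an order of 1.06. The forecast stands at an order of 0.95, “close to first order”, lower than this reckoning, and at 69 % for the autumn run.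

The flask gives 69.1 % for the autumn run and an order of 1.0, on this scheme:

    catalyst + starting material + reagent → target + catalyst (14880 M⁻² min⁻¹)
    catalyst + starting material ⇌ idle catalyst-substrate complex, settled at all times (24.70 M⁻¹)
    target + reagent → side product (3.144 M⁻¹ min⁻¹)

The autumn odds per catalyst are therefore 1.12 mM⁻¹, against 1.10 mM⁻¹ reckoned. The path from target and reagent to side product moves the readings by 68 times their scatter, root mean square, and those same readings gave 1.23 mM⁻¹ and 1.19 mM⁻¹. In the dawn run, at the spring catalyst charge, 1.23 mM⁻¹ means odds of 0.985, and the dawn run stands at odds of one at 4.57 min, against 6.64 min in the spring run.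

The runs are calculated for substances that don't exist, noise included.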